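The route rests on cutting both pyrrole rings of the indolo[2,3-a]carbazole at N11–C11a and N12–C11b. This unfolds the pentacycle into a symmetric para-terphenyl: a 2,3-dimethoxybenzene core flanked at C1 and C4 by 4-chloro-2-nitrophenyl groups. A single phosphine-mediated double Cadogan deoxygenation then makes both C–N bonds and both five-membered rings and delivers the target directly. The step exploits the central benzene ring (C4b–C5–C6–C6a–C11a–C11b). C5 and C6 already carry OMe, so beside each biaryl bond the only C–H carbon is C11b or C11a, and only the [2,3-a] fusion can form. The terphenyl is assembled from veratrole by 3,6-diborylation and a twofold Suzuki coupling.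

Key step: step 3

Remark on the chemistry: the target is planar, C2v-symmetric and has no stereocentre, so it is achiral and no step needs stereocontrol; its chlorines (C2, C9) lie para to the biaryl carbons C4a/C6b, which maps onto a 4-chloro-2-nitrophenyl unit.

Step 1
Reactants: 1 veratrole (1,2-dimethoxybenzene)
Product: 3 2,2'-(2,3-dimethoxy-1,4-phenylene)bis(4,4,5,5-tetramethyl-1,3,2-dioxaborolane), via 3,6-dilithioveratrole 2 (not isolated)
Conditions: n-BuLi (3 equiv), TMEDA (3 equiv), hexane/Et2O, 0 °C → rt, 24 h; iPrOBpin (4 equiv), −78 °C → rt; cold 1 M HCl quench; recrystallisation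
Reagents that add atoms: 2-isopropoxy-4,4,5,5-tetramethyl-1,3,2-dioxaborolane (iPrOBpin), CC(C)OB1OC(C)(C)C(C)(C)O1; n-butyllithium, [Li]CCCC (supplies only the lithium of 2)
Why: Twofold directed ortho-metalation, in which each methoxy oxygen guides TMEDA-activated n-BuLi to its single free ortho carbon (C3 and C6), followed by electrophilic trapping of both C–Li bonds with the borate ester to give the pinacol boronate directly.

Step 2
Reactants: 3 2,2'-(2,3-dimethoxy-1,4-phenylene)bis(4,4,5,5-tetramethyl-1,3,2-dioxaborolane); 4 1-bromo-4-chloro-2-nitrobenzene (2.3 equiv)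
Product: 6 4,4''-dichloro-2',3'-dimethoxy-2,2''-dinitro-1,1':4',1''-terphenyl, via monoarylated boronate 5 (not isolated)
Conditions: Pd(dppf)Cl2·CH2Cl2 (5 mol %), K2CO3 (4 equiv), 1,4-dioxane/H2O (4:1), 85 °C, Ar; silica plug with thiol scavenger, then recrystallisation to remove Pd
Reagents that add atoms: none
Why: Twofold Suzuki–Miyaura coupling, in which oxidative addition takes the weaker C–Br bond activated by the ortho nitro group, while the C–Cl bond (meta to NO2) is not touched by dppf-ligated palladium at this temperature, and the excess of 4 drives the second coupling.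

Step 3
Reactants: 6 4,4''-dichloro-2',3'-dimethoxy-2,2''-dinitro-1,1':4',1''-terphenyl
Product: 8 Borregomycin E (2,9-dichloro-5,6-dimethoxy-11,12-dihydroindolo[2,3-a]carbazole), via mono-closed nitroarylcarbazole 7 (not isolated)
Conditions: PPh3 (6 equiv), o-dichlorobenzene, 180 °C (reflux), Ar, 16–24 h; cool, dilute with MeOH, filter, SiO2
Reagents that add atoms: none
Why: Cadogan reductive cyclisation of a 2-nitrobiaryl, run at both ends of the terphenyl in one pot: PPh3 strips the oxygens of each nitro group one at a time (NO2 to N=O to a nitrene or phosphorus-bound nitrenoid), so four equivalents are consumed. The electron-deficient nitrogen then bonds to the ortho C–H carbon of the central ring across the biaryl bond in a five-atom, six-electron electrocyclic closure (equivalent to singlet-nitrene attack on the arene π system), and a hydrogen shift from that carbon to nitrogen restores aromaticity. The first closure makes N12–C11b and one pyrrole ring (7); the second, at C1–H of that carbazole, makes N11–C11a and the other pyrrole ring, each ring being five-membered and fused on both sides to benzene rings. No stereocentre is formed, the product being planar and achiral. The selectivity needed is regiochemical, between the two central-ring carbons ortho to each biaryl bond, and the substrate settles it: one of them (C2'/C3' of 6, later C5/C6) carries OMe and has no hydrogen to give up, whereas the open one lies para to the farther methoxy group and is activated towards electrophilic nitrogen, so the linear [3,2-b] isomer open to unsubstituted dinitro-para-terphenyls is excluded. PPh3 is chosen over a trialkyl phosphite because it cannot alkylate the new N–H groups, the aryl chlorides have no pathway to react once palladium residues are removed, and twofold closures of this type on dinitroterphenyls with blocked alternative positions are an established entry to indolo[2,3-a]carbazoles.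

Compound list
1 | veratrole (1,2-dimethoxybenzene) | COc1ccccc1OC | starting material
2 | 3,6-dilithioveratrole (1,4-dilithio-2,3-dimethoxybenzene) | COc1c([Li])ccc([Li])c1OC | intermediate (not isolated)
3 | 2,2'-(2,3-dimethoxy-1,4-phenylene)bis(4,4,5,5-tetramethyl-1,3,2-dioxaborolane) | COc1c(B2OC(C)(C)C(C)(C)O2)ccc(B2OC(C)(C)C(C)(C)O2)c1OC | intermediate
4 | 1-bromo-4-chloro-2-nitrobenzene | O=[N+]([O-])c1cc(Cl)ccc1Br | starting material
5 | 2-(4'-chloro-2,3-dimethoxy-2'-nitro-[1,1'-biphenyl]-4-yl)-4,4,5,5-tetramethyl-1,3,2-dioxaborolane | COc1c(B2OC(C)(C)C(C)(C)O2)ccc(-c2ccc(Cl)cc2[N+](=O)[O-])c1OC | intermediate (not isolated)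
6 | 4,4''-dichloro-2',3'-dimethoxy-2,2''-dinitro-1,1':4',1''-terphenyl | COc1c(OC)c(-c2ccc(Cl)cc2[N+](=O)[O-])ccc1-c1ccc(Cl)cc1[N+](=O)[O-] | intermediate
7 | 7-chloro-2-(4-chloro-2-nitrophenyl)-3,4-dimethoxy-9H-carbazole | COc1c(OC)c(-c2ccc(Cl)cc2[N+](=O)[O-])cc2[nH]c3cc(Cl)ccc3c12 | intermediate (not isolated)
8 | Borregomycin E (2,9-dichloro-5,6-dimethoxy-11,12-dihydroindolo[2,3-a]carbazole; achiral) | COc1c(OC)c2c3ccc(Cl)cc3[nH]c2c2[nH]c3cc(Cl)ccc3c12 | target

Total step count: 3. Longest linear sequence: 3.

Steps most likely to fail

**Step 3.**
- What may go wrong: the cascade may stall after the first ring closure. The nitrogen may engage the methoxy-bearing ortho carbon or the O–CH3 group instead of the free C–H. Long heating at 180 °C may also degrade the electron-rich product.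
- The fallback keeps the same two bonds but changes the nitrogen precursor and runs far cooler, setting out from 6.
- Chemoselective hydrogenation over sulfided Pt/C (H2, EtOAc/THF, rt, C–Cl retained) should give 4,4''-dichloro-2',3'-dimethoxy-[1,1':4',1''-terphenyl]-2,2''-diamine F1.
- Diazotisation (NaNO2, aq HCl/AcOH, 0 °C) should give 4,4''-dichloro-2',3'-dimethoxy-[1,1':4',1''-terphenyl]-2,2''-bis(diazonium) dichloride F2.
- Treating this in the same flask with NaN3 should give 2,2''-diazido-4,4''-dichloro-2',3'-dimethoxy-1,1':4',1''-terphenyl F3.
- Rhodium(II) carboxylate-catalysed decomposition of both azides (Rh2(O2CC7H15)4, 4 Å MS, toluene, 60 °C) is a known carbazole synthesis from 2-azidobiaryls. It should close both rings and come back to the route at 8.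

**Step 1.**
- What may go wrong: the second deprotonation may be incomplete, and aryllithium may add more than once at boron. The resulting mono- and bis-borylated material would be hard to separate.
- The fallback sets out from 2 and separates metalation from boron installation.
- Quenching with iodine (THF, −78 °C → rt) should give 1,4-diiodo-2,3-dimethoxybenzene F4, a crystalline solid that recrystallisation should free from mono-iodinated material.
- A twofold Miyaura borylation (B2pin2, Pd(dppf)Cl2, KOAc, dioxane, 90 °C) then comes back to the route at 3.

**Step 2.**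
- What may go wrong: protodeboronation of the ortho-methoxy boronate in the aqueous base may outrun the second coupling, so the reaction stops at the mono-arylated stage.
- The fallback is anhydrous and boron-free, setting out from 2 (made from 1 as in step 1).
- Transmetalation with ZnCl2 (THF, 0 °C → rt, enough to consume all organolithium) should give (2,3-dimethoxy-1,4-phenylene)bis(chlorozinc) F5.
- A twofold Negishi coupling with 4 (Pd(PPh3)4, THF, rt → 50 °C) follows. Arylzinc reagents tolerate nitro groups and again select C–Br over C–Cl. This comes back to the route at 6 and bypasses 3.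

Further compounds
F1 | step 3 | 4,4''-dichloro-2',3'-dimethoxy-[1,1':4',1''-terphenyl]-2,2''-diamine | COc1c(OC)c(-c2ccc(Cl)cc2N)ccc1-c1ccc(Cl)cc1N
F2 | step 3 | 4,4''-dichloro-2',3'-dimethoxy-[1,1':4',1''-terphenyl]-2,2''-bis(diazonium) dichloride | COc1c(OC)c(-c2ccc(Cl)cc2[N+]#N)ccc1-c1ccc(Cl)cc1[N+]#N.[Cl-].[Cl-]
F3 | step 3 | 2,2''-diazido-4,4''-dichloro-2',3'-dimethoxy-1,1':4',1''-terphenyl | COc1c(OC)c(-c2ccc(Cl)cc2N=[N+]=[N-])ccc1-c1ccc(Cl)cc1N=[N+]=[N-]
F4 | step 1 | 1,4-diiodo-2,3-dimethoxybenzene | COc1c(I)ccc(I)c1OC
F5 | step 2 | (2,3-dimethoxy-1,4-phenylene)bis(chlorozinc) | COc1c([Zn]Cl)ccc([Zn]Cl)c1OC
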